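## Retrosynthetic overview

1. The enol ester comes from keto aldehyde 23 by O-acylation of the aldehyde enol. 23 comes from ozonolysis of a cis-fused methylcyclohexene (temporary ring Q), so both side chains and the C4/C16 stereocentres derive from one cycloaddition.
2. Ring Q: exo-face Diels–Alder reaction of tricyclic enone 15 with a 2-silyloxy-3-methylbutadiene, then exchange of the enol oxygen for H (enol triflate, formate reduction).
3. The cycloheptenone (ring A) of 15: Saegusa–Ito one-carbon ring expansion of the cyclohexanone in tricyclic ketone 10.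
4. Rings B (cyclohexane) and P (pyran) form together by Lewis acid bicyclisation of the Morita–Baylis–Hillman alcohol 9 onto a six-membered ring A.
5. C13 is set by copper-catalysed asymmetric conjugate addition of Me3Al. Ring order: A (six-membered, from the starting enone), then B and P in one step, then A expanded to seven, then Q made and cleaved.

Assumption: atom labels follow the target chain C1H3–C2(=O)–C3H2–C4H–C5(=O)–C6H–C7H2–O8–C9(CH3)2–C10H–C11H2–C12H2–C13(CH3)–C16H–C17H=C18H–O-acyl, with C14H2 linking C13 and C15H and ring bonds C4–C16, C6–C15, C10–C15; in these labels the target is (4R,6S,10R,13S,15S,16S). Both enantiomers of the phosphoramidite ligand and 3-methylbut-2-enoic anhydride are taken as purchasable. "Exo" means the face of ring A away from the C10–C11–C12 bridge.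

## Route

Step 1
Reactants: 1 5-bromo-2-methylpent-2-ene; 2 3-ethoxycyclohex-2-en-1-one
Product: 5 3-(4-methylpent-3-en-1-yl)cyclohex-2-en-1-one, via Grignard reagent 3 (not isolated), via magnesium alkoxide adduct 4 (not isolated)
Conditions: Mg, THF, 40 °C; then 2, 0 °C → rt; then aq. HCl, rt
Reagents that add atoms: water, O
Why: Grignard 1,2-addition to the vinylogous ester followed by acid hydrolysis with carbonyl transposition (Stork–Danheiser sequence) gives the 3-alkyl enone; no stereocentre is formed.

Step 2
Reactants: 5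
Product: 7 (R)-3-methyl-3-(4-methylpent-3-en-1-yl)cyclohexan-1-one, via aluminium enolate 6 (not isolated)
Conditions: Me3Al (1.5 equiv), copper thiophene-2-carboxylate Cu(O2CC4H3S) (2 mol %), O,O'-(biphenyl-2,2'-diyl) N,N-bis(1-phenylethyl)phosphoramidite (4 mol %, the enantiomer that gives R), Et2O, −30 °C; aq. NH4Cl
Reagents that add atoms: trimethylaluminium, C[Al](C)C
Why: Copper-catalysed asymmetric conjugate addition of Me3Al to a 3-alkylcyclohexenone creates the C13 quaternary stereocentre under ligand control (typically above 90% ee for this substrate class).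

Step 3
Reactants: 7
Product: 8 (S)-5-methyl-5-(4-methylpent-3-en-1-yl)cyclohex-2-en-1-one
Conditions: 2-iodoxybenzoic acid (IBX, 2 equiv), DMSO/toluene, 70 °C
Reagents that add atoms: none
Why: IBX dehydrogenation of the ketone can only go away from the quaternary carbon, so a single enone forms and the stereocentre is untouched (the descriptor changes only by priority).

Step 4
Reactants: 8
Product: 9 (S)-2-(hydroxymethyl)-5-methyl-5-(4-methylpent-3-en-1-yl)cyclohex-2-en-1-one
Conditions: 37% aq. HCHO, 4-(dimethylamino)pyridine (20 mol %), THF/H2O, rt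
Reagents that add atoms: formaldehyde, C=O
Why: Morita–Baylis–Hillman reaction: the amine adds to the unhindered β-carbon and the resulting enolate hydroxymethylates C6; no new stereocentre.

Step 5
Reactants: 9
Product: 10 (6S,10R,13S,15S)-tricyclic keto ether: ring A cyclohexanone C5(=O)/C6/C15/C14/C13/C16 bridged with ring B C13/C14/C15/C10/C11/C12 (a 13-methylbicyclo[3.3.1]nonanone) and fused 9,9-dimethyltetrahydropyran ring P C6/C7/O8/C9/C10/C15; H6 H10 H15 all cis
Conditions: BF3·OEt2 (1.2 equiv), CH2Cl2, −78 → −20 °C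
Reagents that add atoms: none
Why: Lewis acid-promoted cation–olefin (Michael/Prins-type) bicyclisation: the axial side chain on C13 reaches the enone β-carbon C15 only on its own face through a chair transition state with the incipient C9 cation equatorial, the C7 hydroxyl captures that cation to close the pyran, and ketonisation gives the only strain-free all-cis C6/C15/C10 arrangement.

Step 6
Reactants: 10
Product: 12 (6S,10R,13S,15S)-trimethylsilyl enol ether of 10 with the C5=C16 double bond, via lithium enolate 11 (not isolated)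
Conditions: LiN(iPr)2, THF, −78 °C; then Me3SiCl, −78 → 0 °C
Reagents that add atoms: chlorotrimethylsilane, C[Si](C)(C)Cl
Why: Kinetic deprotonation takes the methylene C16 rather than the ring-fusion methine C6, and O-silylation fixes the enol ether regiochemistry; no stereocentre changes.

Step 7
Reactants: 12
Product: 13 (6S,10R,13S,15S)-siloxycyclopropane: 12 with a CH2 (C4) bridging C5 and C16 on the exo face; C5 bears OSiMe3
Conditions: Et2Zn, CH2I2, CH2Cl2, 0 °C → rt
Reagents that add atoms: diiodomethane, ICI
Why: Simmons–Smith (Furukawa) cyclopropanation of the electron-rich silyl enol ether, the only alkene present; the new cyclopropane stereocentres are destroyed in the next step.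

Step 8
Reactants: 13
Product: 15 (6S,10R,13S,15S)-tricyclic enone: ring A is now the cyclohept-2-enone C5(=O)/C4H=C16H/C13/C14/C15/C6; rings B and P as in 10, via chloro ketone 14 (not isolated)
Conditions: FeCl3 (2.2 equiv), DMF, 0 °C → rt; then NaOAc, MeOH, 65 °C
Reagents that add atoms: none
Why: Saegusa–Ito ring expansion: one-electron oxidation opens the siloxycyclopropane at the ring-fusion bond to a C16 radical that is chlorinated, and E1cB loss of HCl gives the cycloheptenone with C4 inserted between C5 and C16; C6, C10, C13 and C15 are unchanged.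

Step 9
Reactants: 16 3-methylbut-3-en-2-one
Product: 17 tert-butyldimethyl[(3-methylbuta-1,3-dien-2-yl)oxy]silane
Conditions: tBuMe2SiOTf, Et3N, CH2Cl2, 0 °C
Reagents that add atoms: tert-butyldimethylsilyl trifluoromethanesulfonate, CC(C)(C)[Si](C)(C)OS(=O)(=O)C(F)(F)F
Why: Soft enolisation and O-silylation of the methyl ketone, which has only one enolisable position, gives the 2-silyloxy diene.

Step 10
Reactants: 15; 17
Product: 18 (4R,6S,10R,13S,15S,16S)-tetracyclic silyl enol ether: ring Q C4/C3H2/C2(CH3)=C18(OSiMe2tBu)/C17H2/C16 cis-fused to ring A of 15 on the exo face; C5 ketone retained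
Conditions: 17 (3 equiv), HN(SO2CF3)2 (10 mol %), CH2Cl2, −78 → −40 °C; Et3N quench
Reagents that add atoms: none
Why: Acid-catalysed Diels–Alder reaction (stepwise Mukaiyama–Michael/Michael limit): the siloxy group sends the diene CH2 next to C–OSi onto the β-carbon C16 ("para" rule), both bonds form on the exo face, and the suprafacial ring fusion sets C4 and C16 cis in one step.

Step 11
Reactants: 18
Product: 20 (4R,6S,10R,13S,15S,16S)-enol triflate: 18 with OSO2CF3 in place of the siloxy group at C18, via caesium enolate 19 (not isolated)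
Conditions: CsF, PhN(SO2CF3)2, MeOCH2CH2OMe, rt
Reagents that add atoms: N-phenylbis(trifluoromethanesulfonimide), O=S(=O)(N(c1ccccc1)S(=O)(=O)C(F)(F)F)C(F)(F)F
Why: Fluoride cleaves the O–Si bond and the enolate is triflated in situ with retention of the tetrasubstituted enol regiochemistry; no stereocentre is involved.

Step 12
Reactants: 20
Product: 21 (4R,6S,10R,13S,15S,16S)-cyclohexene: ring Q is C4/C3H2/C2(CH3)=C18H/C17H2/C16
Conditions: Pd(OAc)2 (5 mol %), PPh3 (10 mol %), HCO2H, Bu3N, DMF, 60 °C
Reagents that add atoms: none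
Why: Palladium-catalysed formate reduction of the enol triflate (oxidative addition, decarboxylation of formate, C–H reductive elimination) replaces OTf by H without moving the double bond.

Step 13
Reactants: 21
Product: 23 (4R,6S,10R,13S,15S,16S)-keto aldehyde: C4 carries CH2C(=O)CH3 and C16 carries CH2CHO, via ozonide 22 (not isolated)
Conditions: O3, CH2Cl2, −78 °C; then Me2S, −78 °C → rt
Reagents that add atoms: ozone, [O-][O+]=O
Why: Ozonolysis with reductive work-up cleaves the only C=C bond, turning C2 into the methyl ketone and C18 into the aldehyde, so the cis ring fusion becomes the cis acetonyl/formylmethyl pair.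

Step 14
Reactants: 23; 24 3-methylbut-2-enoic anhydride
Product: 25 target: (4R,6S,10R,13S,15S,16S)-(E)-enol 3-methylbut-2-enoate
Conditions: 24 (4 equiv), Et3N, 4-(dimethylamino)pyridine (20 mol %), MeCN, 50 °C
Reagents that add atoms: none
Why: Amine-mediated enolisation and O-acylation of the aldehyde, which enolises far more readily than either ketone, gives the enol ester; the E isomer should predominate because the Z isomer puts the acyloxy group cis to the quaternary-flanked C16, and any Z isomer is removed by chromatography.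

## Compound list

1 | 5-bromo-2-methylpent-2-ene | CC(C)=CCCBr | starting material
2 | 3-ethoxycyclohex-2-en-1-one | CCOC1=CC(=O)CCC1 | starting material
3 | (4-methylpent-3-en-1-yl)magnesium bromide (not isolated) | CC(C)=CCC[Mg]Br | intermediate
4 | bromomagnesium 3-ethoxy-1-(4-methylpent-3-en-1-yl)cyclohex-2-en-1-olate, racemic (not isolated) | CCOC1=CC(CCC=C(C)C)(O[Mg]Br)CCC1 | intermediate
5 | 3-(4-methylpent-3-en-1-yl)cyclohex-2-en-1-one | CC(C)=CCCC1=CC(=O)CCC1 | intermediate
6 | dimethylaluminium (R)-3-methyl-3-(4-methylpent-3-en-1-yl)cyclohex-1-en-1-olate (not isolated) | CC(C)=CCC[C@@]1(C)CCCC(O[Al](C)C)=C1 | intermediate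
7 | (R)-3-methyl-3-(4-methylpent-3-en-1-yl)cyclohexan-1-one | CC(C)=CCC[C@@]1(C)CCCC(=O)C1 | intermediate
8 | (S)-5-methyl-5-(4-methylpent-3-en-1-yl)cyclohex-2-en-1-one | CC(C)=CCC[C@@]1(C)CC=CC(=O)C1 | intermediate
9 | (S)-2-(hydroxymethyl)-5-methyl-5-(4-methylpent-3-en-1-yl)cyclohex-2-en-1-one | CC(C)=CCC[C@@]1(C)CC=C(CO)C(=O)C1 | intermediate
10 | (6S,10R,13S,15S)-tricyclic keto ether (rings A six-membered, B, P; all-cis H6/H10/H15) | O=C1[C@@H]2COC(C)(C)[C@@H]3CC[C@@](C)(C[C@@H]32)C1 | intermediate
11 | lithium C5=C16 enolate of 10 (not isolated) | [Li]OC=1[C@@H]2COC(C)(C)[C@@H]3CC[C@@](C)(C[C@@H]32)C=1 | intermediate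
12 | (6S,10R,13S,15S)-trimethylsilyl enol ether of 10 (C5=C16) | C[Si](C)(C)OC=1[C@@H]2COC(C)(C)[C@@H]3CC[C@@](C)(C[C@@H]32)C=1 | intermediate
13 | (6S,10R,13S,15S)-siloxycyclopropane (C4 bridging C5 and C16, exo) | C[Si](C)(C)O[C@]14[C@@H]2COC(C)(C)[C@@H]3CC[C@@](C)(C[C@@H]32)[C@H]1C4 | intermediate
14 | (6S,10R,13S,15S)-16-chloro cycloheptanone, both C16 epimers (not isolated) | O=C1[C@@H]2COC(C)(C)[C@@H]3CC[C@@](C)(C[C@@H]32)C(Cl)C1 | intermediate
15 | (6S,10R,13S,15S)-tricyclic enone (ring A = cyclohept-2-enone, C4=C16) | O=C1[C@@H]2COC(C)(C)[C@@H]3CC[C@@](C)(C[C@@H]32)C=C1 | intermediate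
16 | 3-methylbut-3-en-2-one | CC(=O)C(C)=C | starting material
17 | tert-butyldimethyl[(3-methylbuta-1,3-dien-2-yl)oxy]silane | C=C(C)C(=C)O[Si](C)(C)C(C)(C)C | intermediate
18 | (4R,6S,10R,13S,15S,16S)-tetracyclic silyl enol ether (ring Q cis-fused at C4–C16) | CC=4C[C@H]1C(=O)[C@@H]2COC(C)(C)[C@@H]3CC[C@@](C)(C[C@@H]32)[C@H]1CC=4O[Si](C)(C)C(C)(C)C | intermediate
19 | caesium enolate of 18 at C18 (not isolated) | CC=4C[C@H]1C(=O)[C@@H]2COC(C)(C)[C@@H]3CC[C@@](C)(C[C@@H]32)[C@H]1CC=4[O-].[Cs+] | intermediate
20 | (4R,6S,10R,13S,15S,16S)-enol triflate at C18 | CC=4C[C@H]1C(=O)[C@@H]2COC(C)(C)[C@@H]3CC[C@@](C)(C[C@@H]32)[C@H]1CC=4OS(=O)(=O)C(F)(F)F | intermediate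
21 | (4R,6S,10R,13S,15S,16S)-tetracyclic cyclohexene (C2(CH3)=C18H) | CC=4C[C@H]1C(=O)[C@@H]2COC(C)(C)[C@@H]3CC[C@@](C)(C[C@@H]32)[C@H]1CC=4 | intermediate
22 | ozonide (1,2,4-trioxolane across C2 and C18) of 21 (not isolated) | CC45C[C@H]1C(=O)[C@@H]2COC(C)(C)[C@@H]3CC[C@@](C)(C[C@@H]32)[C@H]1CC(OO4)O5 | intermediate
23 | (4R,6S,10R,13S,15S,16S)-keto aldehyde (C4–CH2COCH3, C16–CH2CHO) | CC(=O)C[C@H]1C(=O)[C@@H]2COC(C)(C)[C@@H]3CC[C@@](C)(C[C@@H]32)[C@H]1CC=O | intermediate
24 | 3-methylbut-2-enoic anhydride | CC(C)=CC(=O)OC(=O)C=C(C)C | starting material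
25 | target, (4R,6S,10R,13S,15S,16S)-(E)-enol 3-methylbut-2-enoate (CNP0281755.2) | CC(=O)C[C@H]1C(=O)[C@@H]2COC(C)(C)[C@@H]3CC[C@@](C)(C[C@@H]32)[C@H]1/C=C/OC(=O)C=C(C)C | target

## Step count and risks

Total step count: 14. Longest linear sequence: 13 (steps 1–8 and 10–14; step 9 is a one-step side branch).

The three steps most likely to fail:

Bicyclisation (step 5). The alkene could attack the carbonyl carbon C5 instead of C15, or the C9 cation could lose a proton before the hydroxyl captures it. The fallback sets out from 9. Oxidation of the allylic alcohol with MnO2 gives the 2-formyl enone F1. Its O=C7–C6=C15 unit is a 1-oxadiene that undergoes an intramolecular inverse-electron-demand hetero-Diels–Alder reaction with the trisubstituted alkene (toluene, 80 °C, or Me2AlCl at low temperature), giving the dihydropyran-fused vinylogous ester F2 with the C15–C10 and O8–C9 bonds formed in an unambiguous sense. Hydrogenation of the C6=C7 enol ether bond (H2, Pd/C, EtOAc) comes back to the route at 10.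

Diels–Alder reaction (step 10). The β-carbon C16 is neopentylic, the silyloxy diene is acid-sensitive, and the new C4 centre is epimerisable. The fallback sets out from 15 and builds ring Q stepwise. TiCl4-promoted Hosomi–Sakurai addition of allyltrimethylsilane to the exo face gives the 16-allyl ketone F3. Kinetic C4 enolate formation (LiN(iPr)2) and alkylation with 3-bromo-2-methylpropene gives the allyl methallyl ketone F4. Ring-closing metathesis of the two cis chains (second-generation Grubbs catalyst) closes the cyclohexene and comes back to the route at 21.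

Enol ester formation (step 14). The E/Z ratio is not guaranteed, the keto aldehyde can undergo intramolecular aldol reaction, and the anhydride can deconjugate. The fallback sets out from 15 and makes the C18–O bond by a stereoretentive coupling instead of enolisation. Copper-catalysed 1,4-addition of vinylmagnesium bromide (CuBr·SMe2) on the exo face, interception of the enolate at C4 with 2-nitropropene and acidic Nef work-up give the vinyl acetonyl diketone F5. Cross-metathesis with pinacol vinylboronate (second-generation Hoveyda–Grubbs catalyst) gives the (E)-alkenyl pinacol boronate F6. KHF2 converts it into the potassium (E)-alkenyltrifluoroborate F7. Cu(OAc)2-mediated oxidative coupling with 3-methylbut-2-enoic acid (4-(dimethylamino)pyridine, molecular sieves, O2) forms the enol ester with retention of the E geometry and comes back to the route at 25.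

## Further compounds

F1 | step 5 | (S)-4-methyl-4-(4-methylpent-3-en-1-yl)-6-oxocyclohex-1-ene-1-carbaldehyde | CC(C)=CCC[C@@]1(C)CC=C(C=O)C(=O)C1
F2 | step 5 | (10R,13S,15S)-6,7-didehydro analogue of 10 (dihydropyran-fused vinylogous ester) | O=C1C2=COC(C)(C)[C@@H]3CC[C@@](C)(C[C@@H]32)C1
F3 | step 10 | (6S,10R,13S,15S,16S)-16-allyl cycloheptanone (15 with allyl added at C16, exo) | O=C1[C@@H]2COC(C)(C)[C@@H]3CC[C@@](C)(C[C@@H]32)[C@@H](CC=C)C1
F4 | step 10 | (4R,6S,10R,13S,15S,16S)-16-allyl-4-(2-methylallyl) cycloheptanone | C=C(C)C[C@H]1C(=O)[C@@H]2COC(C)(C)[C@@H]3CC[C@@](C)(C[C@@H]32)[C@H]1CC=C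
F5 | step 14 | (4R,6S,10R,13S,15S,16S)-4-(2-oxopropyl)-16-vinyl cycloheptanone | CC(=O)C[C@H]1C(=O)[C@@H]2COC(C)(C)[C@@H]3CC[C@@](C)(C[C@@H]32)[C@H]1C=C
F6 | step 14 | (4R,6S,10R,13S,15S,16S)-(E)-alkenyl pinacol boronate (Bpin on C18) | CC(=O)C[C@H]1C(=O)[C@@H]2COC(C)(C)[C@@H]3CC[C@@](C)(C[C@@H]32)[C@H]1/C=C/B4OC(C)(C)C(C)(C)O4
F7 | step 14 | potassium (4R,6S,10R,13S,15S,16S)-(E)-alkenyltrifluoroborate | CC(=O)C[C@H]1C(=O)[C@@H]2COC(C)(C)[C@@H]3CC[C@@](C)(C[C@@H]32)[C@H]1/C=C/[B-](F)(F)F.[K+]
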